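Readings and results stem from a simulated flask with constants of no real substance, and the scatter is random.

Target at 2.5 d, as a percentage of the substrate charged, reads 27.4% in the west run and 14.3% in the north run, less at the higher substrate charge.

| flask | substrate | reagent in the second phase | protic impurity | remark | time | volume of the second phase over the first |
|---|---|---|---|---|---|---|
| west | 0.050 M | 0.25 M | 2 mM | run made earlier |  |  |
| north | 0.20 M | 0.25 M | 2 mM | run made earlier |  |  |
| east | 0.10 M | 0.25 M | 4 mM | run made earlier |  |  |
| flask | 0.10 M | 0.250 M | 2.00 mM |  | 2.5 d | 2.0 |

| run | time / d | target / % |
|---|---|---|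
| west | 0.333 | 6.8 |
| west | 0.625 | 13.9 |
| west | 1.04 | 19.4 |
| west | 1.25 | 20.8 |
| west | 1.67 | 24.8 |
| west | 2.00 | 24.5 |
| west | 2.50 | 27.4 |
| north | 0.208 | 2.2 |
| north | 0.333 | 5.9 |
| north | 0.500 | 7.2 |
| north | 0.625 | 8.4 |
| north | 1.04 | 11.5 |
| north | 1.67 | 13.8 |
| north | 2.50 | 14.3 |
| east | 0.208 | 3.6 |
| east | 0.417 | 8.4 |
| east | 0.625 | 9.8 |
| east | 1.25 | 16.2 |
| east | 2.50 | 19.5 |

(readings scatter by 1 percentage point)

- in the second phase: reagent in the second phase; everything else is in the first
- charges count per volume of the first phase; a concentration in a rate is the amount of a species over the volume of its own phase; every rate counts per litre of the first phase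
- the earlier runs hold the two phases in the same ratio of volumes as the flask asked about

* the target standing at 2.5 d, as a percentage of the substrate charged
* the change that raises the amount of target at 2.5 d, in percent of the substrate charged most ("none" if none brings more than 2 percentage points) (dawn / autumn / none)
* amount of target at 2.5 d, in percent of the substrate charged, after dawn

- dawn: doubling the transfer coefficient of the reagent in the second phase, all else as stated
- autumn: doubling the amount of reagent in the second phase, all else as stated

I take the settings in turn. For substrate, I divide the two yields at one reading time, so that time drops out. The yield slope, the logarithm of that ratio over the logarithm of the ratio of charges, is 0.469, which makes target an apparent order of 0.531 in substrate. By hand, the flask at 0.10 M reads 19.8%, give or take the scatter of 1 percentage point. For protic impurity, the east run holds twice the flask's amount and reads 19.5%, about the same, so I drop that setting. No run varies the reagent, but I assume that yield follows the ratio of reagent to substrate. Autumn's ratio of 5.00 then repeats west's 5.00, and so west's reading, a gain of 7.6 points. No run varies the transfer coefficient either, and the slope gives me nothing for dawn.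

The forecast says 19.7% (from 18.5% to 21%), chooses autumn because doubling the reagent “raises both the driving force and probably the plateau”, and puts dawn at 21.2% (from 19.7% to 23.5%).

    reagent in the reaction phase → decomposed reagent (k = 0.0940 h⁻¹)
    2 substrate → self-condensation product (k = 0.260 M⁻¹ h⁻¹)
    reagent in the reaction phase + target → over-reacted product (k = 0.260 M⁻¹ h⁻¹)
    substrate + reagent in the reaction phase → target (k = 0.510 M⁻¹ h⁻¹)
    reagent in the reaction phase ⇌ reagent in the second phase, rate k5*([reagent in the reaction phase] - [reagent in the second phase]/K5) per volume of the first phase (partition coefficient = 2.30, kL = 0.210 h⁻¹)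
    reagent in the reaction phase + protic impurity → quenched reagent (k = 16.0 M⁻¹ h⁻¹)

The flask gives 19.9%, against 19.8% from the slope. The better change is autumn, which gains 7.6 points against my 7.6 points, while dawn gains 2.2 points and reaches 22.1%. The neighbour flask at 0.060 M substrate gives 24.8%, and the slope says 25.2%. The flask's target stands at 19.5% at 25.0 d, although at 2.50 d it is still made 1.63 times faster than it is used up. The flask itself has not come to rest, though. By 25.0 d substrate falls from 16.5% to 2.46%, over-reacted product rises from 4.29% to 9.67%, and self-condensation product rises from 59.3% to 68.4%. Reagent in the second phase falls from 37.1% to 0.0253% of its charge.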